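Turn the first step into a time before reading anything else off the runs. This is the problem:

| flask | substrate | partner | capture agent | remark | time |
|---|---|---|---|---|---|
| midnight | 0.078 M | 0.042 M | 7.8 mM | run made earlier |  |
| dawn | 0.078 M | 0.094 M | 7.8 mM | run made earlier |  |
| red | 0.078 M | 0.0624 M | 7.80 mM |  | 3.0 min |
| blue | 0.078 M | 0.0624 M | 7.80 mM |  | 8.0 min |
| amber | 0.078 M | 0.0624 M | 7.80 mM |  | 20 min |

| run | time / min | trapped intermediate / % | triple product / % | single product / % | bis adduct / % | substrate / % |
|---|---|---|---|---|---|---|
| midnight | 0.833 | 0 | 0.8 | 6.8 | 0 | 93.2 |
| midnight | 1.50 | 0.1 | 0.7 | 9.6 | 0.1 | 90.2 |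
| midnight | 2.50 | 0 | 1.5 | 16.2 | 2.4 | 82.2 |
| midnight | 3.00 | 0.7 | 0 | 17.6 | 1.8 | 81.3 |
| dawn | 0.833 | 0.3 | 0 | 12.9 | 1.8 | 86.7 |
| dawn | 1.50 | 0.9 | 0 | 25.5 | 1.1 | 75.6 |
| dawn | 2.50 | 0 | 1.4 | 30.1 | 1.7 | 66.4 |
| dawn | 3.00 | 0 | 0.2 | 33.1 | 4.2 | 62.3 |

(standard deviation of a reading: 1 percentage point)

1. which of these there is most of at the end, counted by the substrate in it, red (trapped intermediate / single product / bis adduct / substrate)
2. which of these there is most of at the end, counted by the substrate in it, blue (trapped intermediate / single product / bis adduct / substrate)
3. which of these there is most of at the end, counted by the substrate in it, amber (trapped intermediate / single product / bis adduct / substrate)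
4. how much there is at the end of the one of these that leads, in percent of the substrate charged: red
5. how much there is at the end of the one of these that leads, in percent of the substrate charged: blue
6. how much there is at the end of the one of these that leads, in percent of the substrate charged: amber

- the numbers in the tables scatter by 1 percentage point (one standard deviation)

I read both earlier runs at their last point, 3.00 min. In the dawn run substrate stands at 62.3 %, a first-order loss rate of 0.158 min⁻¹ while partner averages 0.0793 M, counting one partner per substrate lost. In the midnight run it stands at 81.3 %, which gives 0.0690 min⁻¹ at 0.0347 M. The rates differ by a factor of 2.29 and the partner amounts by 2.29, so the loss follows partner. For partner facing 0.078 M of substrate this reads as 6.45 min, and that is what I carry: the first-step time, the time for one reagent to fall by a factor e with the other held at its charge, a pseudo-first-order time.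

Red, blue and amber are one charge read at three times. At the start the first-step time of substrate is 8.06 min, so red, read at 3.0 min, is still in the opening stage and substrate leads. Bis adduct has to wait for single product: the dawn run shows 4.2 % beside 33.1 % at 3.00 min. In the middle partner falls too, and halving the substrate costs 62.5 % of the partner charged by the first step. Partner then averages 0.0429 M, so I expect substrate at half after 8.12 min. Blue, at 8.0 min, stands about there, and because bis adduct shares the converted half, I keep substrate narrowly ahead. Amber, at 20 min, is well past that point, so single product leads.

The forecast says substrate at 74 % (70 % to 78 %) for red, substrate at 55 % (49 % to 60 %) for blue, and single product at 47 % (41 % to 53 %) for amber, integrating with “partner, which is consumed by both steps”. My half-point puts blue's substrate lower than the forecast does.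

The flasks give substrate at 73.0 % in red, substrate at 53.4 % in blue and single product at 50.0 % in amber, so the forecast holds on the leaders and within its ranges.

    bis adduct + capture agent → trapped intermediate (k = 0.0260 M⁻¹ s⁻¹)
    substrate + partner → single product (k = 0.0350 M⁻¹ s⁻¹)
    partner + single product → bis adduct (k = 0.0130 M⁻¹ s⁻¹)
    partner + bis adduct → triple product (k = 0.00380 M⁻¹ s⁻¹)

In blue at 8.00 min, with partner at 34.7 % of its charge, single product has a half-life of 41 min by the step to bis adduct, against 15.2 min for substrate by the first step at that same partner level, and it is made 3.51 times faster than used up. The forecast neglected trapped intermediate and triple product: in amber, trapped intermediate holds 1.26 % and triple product 0.371 %, against a lead of 11 percentage points. A neighbour of blue is charged with 0.31 M of substrate, so partner, at 0.201 equiv, is the limiting reagent. Its first-step time there is 1.62 min, so 8.0 min is 4.94 such times, which puts partner near 0.717 % and substrate near 79.9 %. That flask gives partner 0.92 %, substrate 80.8 % and single product 18.4 %.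

(The earlier runs and the new flask are calculated with constants of no real substance; scatter was added.)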